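**Assumption:** the 4-OH of 3,4-dihydroxybenzaldehyde is the more acidic and more reactive phenol, so the chromene closes onto C5 (ortho to the 4-O). The target is (2S) by CIP analysis of the SMILES: O > aryl C > CH2 > H.

**Retrosynthesis**
- The flavanone C2–O1 bond is disconnected to an achiral 2′,4′,6′-trihydroxychalcone (5). This is the key symmetry-breaking step: chalcone isomerase picks one enone face to set 2S.
- The chalcone is disconnected (Claisen–Schmidt) into phloroacetophenone (4), a symmetric phloroglucinol-type precursor, and the chromene aldehyde 3.
- The B-ring 2,2-dimethyl-2H-chromene is disconnected by [3+3] annulation (3-methylbut-2-enal, 2) onto the cheap feedstock 3,4-dihydroxybenzaldehyde (1).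
- Rings form in this order: the pyran on the B ring, then the chalcone C=C, then the flavanone heterocycle last.

---

**Step 1**
Reactants: 1 (3,4-dihydroxybenzaldehyde) + 2 (3-methylbut-2-enal)
Product: 3 (8-hydroxy-2,2-dimethyl-2H-chromene-6-carbaldehyde)
Conditions: 2 (2 equiv), ethylenediammonium diacetate (20 mol%), xylene, reflux (Dean–Stark), 12 h
Reagents that add atoms: none beyond the numbered reactants (the catalyst is not incorporated)
Why: This is an amine-catalysed phenol–enal [3+3] annulation (ortho-alkylation, then o-quinone-methide formation and 6π-oxa-electrocyclization). It builds the 2,2-dimethylchromene with the pyran O on C4 and the 3-OH left free, and it creates no stereocenter.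

**Step 2**
Reactants: 3 + 4 (2′,4′,6′-trihydroxyacetophenone)
Product: 5 ((E)-1-(2,4,6-trihydroxyphenyl)-3-(8-hydroxy-2,2-dimethyl-2H-chromen-6-yl)prop-2-en-1-one)
Conditions: 50% aq KOH (≈6 equiv), EtOH, N2, rt, 48 h; then 1 M HCl at 0 °C to pH ≈3, rapid EtOAc extraction, flash chromatography
Reagents that add atoms: none (KOH and HCl only deprotonate and reprotonate)
Why: Claisen–Schmidt condensation. Excess base keeps the phenols as phenolates, so the ring-closed flavanone is held as the ring-opened chalcone. The aldehyde's free 8-OH is meta to the CHO and does not deactivate it. The product is achiral, so no stereocenter is set here.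

**Step 3**
Reactants: 5
Product: 6 ((2S)-5,7-dihydroxy-flavanone with the 2,2-dimethylpyran fused across B-ring C3′/C4′, the target)
Conditions: recombinant chalcone isomerase (Medicago sativa, type I), 50 mM K-phosphate pH 7.0, 5% DMSO, 25 °C, 1–2 h; EtOAc extraction
Reagents that add atoms: none (isomerisation)
Why: Enzymatic intramolecular oxa-Michael addition of a 6′-OH onto the enone, with the enzyme selecting one enone face to give the (2S)-flavanone, with no added reagents. Proposed new method: chalcone isomerase is known to cyclise 2′,4′,6′-trihydroxychalcones with B-ring hydroxy and prenyl substituents to (2S)-flavanones at close to diffusion-controlled rates. Applying it to this B-ring chromene-fused chalcone extends that substrate scope, on the reasoning that the B ring sits in an open hydrophobic pocket. At pH 7 the enzyme far outruns the uncatalysed background cyclisation, which would give racemic product.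

---

**Consistency checks**
- Atom balance: 1 (C7H6O3) + 2 (C5H8O) − H2O gives 3 (C12H12O3). 3 + 4 (C8H8O4) − H2O gives 5 (C20H18O6). Step 3 is an isomerisation, so 6 is C20H18O6, matching the target.
- Ring sizes and substituents: 6 has the 2,2-dimethyl-2H-chromene (O1–CMe2–CH=CH–C) fused at B-ring C3′/C4′, a free 5′-OH (ortho to the pyran O), and 5,7-diOH on the chromanone A ring. This matches the SMILES.
- Functional-group survival: the chromene alkene and free phenols survive base at rt and brief cold dilute acid. Step 3 runs at near-neutral pH, which avoids ring-opening and racemisation of the 5-hydroxyflavanone.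
- Stereochemistry: the only stereocenter, C2, is set in the last step and never touched afterwards.

---

**Compound list**
1 | 3,4-dihydroxybenzaldehyde | O=Cc1ccc(O)c(O)c1 | starting material
2 | 3-methylbut-2-enal | CC(C)=CC=O | starting material
3 | 8-hydroxy-2,2-dimethyl-2H-chromene-6-carbaldehyde | CC1(C)C=Cc2cc(C=O)cc(O)c2O1 | intermediate
4 | 2′,4′,6′-trihydroxyacetophenone (phloroacetophenone) | CC(=O)c1c(O)cc(O)cc1O | starting material
5 | (E)-chalcone: 1-(2,4,6-trihydroxyphenyl)-3-(8-hydroxy-2,2-dimethyl-2H-chromen-6-yl)prop-2-en-1-one | CC1(C)C=Cc2cc(/C=C/C(=O)c3c(O)cc(O)cc3O)cc(O)c2O1 | intermediate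
6 | (2S)-5,7-dihydroxy-flavanone with fused 2,2-dimethylpyran on the B ring | CC1(C)C=Cc2cc([C@@H]3CC(=O)c4c(O)cc(O)cc4O3)cc(O)c2O1 | target

---

**Total steps:** 3. **Longest linear sequence:** 3 (1 → 3 → 5 → 6).

**Three steps most likely to fail**
1. **Step 3 (chalcone isomerase on an unnatural chromene-fused chalcone).** The enzyme may not accept the substrate, or ee may erode from background cyclisation. Fallback: cyclise 5 non-enzymatically (NaOAc, EtOH, reflux) to racemic 6, then resolve by preparative chiral-phase HPLC to isolate the (S)-enantiomer.
2. **Step 1 (regioselectivity and yield of the one-pot chromene annulation).** Attack at C2 (via the 3-OH), or catechol side reactions, may compete. Fallback: selective 4-O-propargylation of 1 (3-chloro-3-methylbut-1-yne, K2CO3/CuI, DMF), then thermal aromatic Claisen rearrangement and 1,5-H shift/6π-electrocyclisation. Only C5 is free, which fixes the regiochemistry.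
3. **Step 2 (Claisen–Schmidt on fully unprotected polyphenols).** Yields may be low, or some chalcone may cyclise to racemic flavanone on work-up. Fallback: Knoevenagel–Doebner conversion of 3 to the (E)-cinnamic acid, then BF3·OEt2 Friedel–Crafts acylation of phloroglucinol to give 5, avoiding the aldol condensation.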